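Sunday's flask left something over: its last two readings stood at 69% and 69%, so 31.0% of the substrate charged had not become product, and with one partner per product 13.7% of the partner was still unused, yet the reading stayed flat.

| flask | substrate | partner | free catalyst | temperature | remark | time |
|---|---|---|---|---|---|---|
| Sunday's | 0.27 M | 0.216 M | 2.7 mM | 25 °C | the very flask that is asked about, followed so far |  |
| Monday's | 0.27 M | 0.43 M | 2.7 mM | 31 °C | run made earlier |  |
| flask | 0.27 M | 0.216 M | 2.7 mM | 25 °C |  | 1.0 h |

| run | time / min | product / % |
|---|---|---|
| Sunday's | 4.00 | 58 |
| Sunday's | 8.00 | 64 |
| Sunday's | 15.0 | 66 |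
| Sunday's | 25.0 | 69 |
| Sunday's | 50.0 | 69 |
| Monday's | 0.667 | 22 |
| Monday's | 1.33 | 45 |
| Monday's | 2.50 | 66 |
| Monday's | 4.00 | 73 |
| Monday's | 8.00 | 76 |

(readings scatter by 2 percentage points)

- product taken out counts as made
- additions bring no volume worth counting

- zeta: at 1.0 h add partner, 50.0% of the amount charged, then wait 1.0 h
- theta: at 1.0 h take out 90% of the product then present, then wait 1.0 h
- beta: change nothing and wait 1.0 h more
- epsilon: at 1.0 h raise the temperature by 20 K, then wait 1.0 h
- gamma: at 1.0 h add free catalyst, 50.0% of the amount charged, then wait 1.0 h

- product, in percent of the substrate first charged, at 1.0 h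
- what to do for the largest gain in product; "none" if nothing gains more than 2 percentage points (zeta / theta / beta / epsilon / gamma / none)
- product present, with what was taken out counted in, in percent of the substrate first charged, after theta
- product present, with what was taken out counted in, in percent of the substrate first charged, after beta

I first read the end of this flask from its own tail, as a count of product made per catalyst charged:

Sunday: 69% × 0.27 M / 2.7 mM = 69.0

This number, the turnover budget, was what I meant to carry. My second way borrowed the budget of Monday's run, taking its last reading, at 8.00 min, as its stop:

Monday: 76.0, which on Sunday's charges gives 76.0%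

The two ways parted by 7 percentage points against a scatter of 2 points, and I trusted the tail, since Monday's number came from 0.43 M of partner and 31 °C. A stop at equilibrium had to pass the same test, so I formed product over unconverted substrate times unused partner, each as a fraction of the substrate charge:

Sunday: 20.2; Monday: 3.80

As read from these scattered readings, that quotient moved by a factor of 5.32 between the two runs, while the budget moved by a factor of 1.10, so I held to the budget as the steadier number and set the equilibrium way aside. I therefore committed to 69% at 1.0 h and to no gain from waiting, heat, more partner or taking product out. In Sunday's flask partner is the limiting reagent, with a ceiling of 80.0%. Fresh catalyst at 50.0% of the charge offered 34 points by the budget, but the ceiling left room for 11 points, so I chose gamma and allowed it that much.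

The forecast gave 69%, chose gamma, and put theta at 70% and beta at 69.5%, reading the stop as “catalyst dying with turnover, not to a reversible stop”.

The flask gave 68.0%, gamma as the best choice with a gain of 5.9 points, less than my allowance, and 68.0% after theta and 68.0% after beta.

    substrate + free catalyst → free catalyst + open intermediate (k = 3.70 M⁻¹ s⁻¹, Ea = 52.0 kJ mol⁻¹)
    free catalyst + open intermediate ⇌ catalyst intermediate (K = 23.0 M⁻¹, k = 14.0 M⁻¹ s⁻¹, Ea = 38.0 kJ mol⁻¹, ΔH = −19.0 kJ mol⁻¹)
    partner + catalyst intermediate → free catalyst + product (k = 10.0 M⁻¹ s⁻¹, Ea = 46.0 kJ mol⁻¹)
    free catalyst + product → spent catalyst (k = 0.0550 M⁻¹ s⁻¹, Ea = 53.0 kJ mol⁻¹)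
    (constants at 25 °C)

In Sunday's flask the step to spent catalyst, taken by itself, gave free catalyst a half-life of 3.6 min at 1.13 min, far shorter than the 1.0 h asked about, and at that hour spent catalyst stood at 100%. At that hour Sunday's flask also held 14.8% of the substrate as open intermediate, which the product number doesn't show, yet product still stood at 68.0% at 600 min. In a neighbour flask with 0.054 M of partner, the budget offers 69.0% but the partner charge allows 20.0%, less, and that neighbour gave 19.1% with partner at 0%.

The numbers in the tables are simulated for substances that don't exist, and the scatter is random.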